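## Structural features

2'-Methoxylupalbigenin is an isoflavone: a 4H-chromen-4-one (benzo ring A fused to pyranone ring C) carrying aryl ring B at C3. It has no stereocentre, and the only stereo-element met on the way is an alkene geometry that does not reach the target. Ring A is a phloroglucinol ring in which all six carbons differ: C8a bears the ring oxygen O1, C4a the carbonyl carbon C4, C5 and C7 hydroxyl groups, C6 a prenyl group between them, and C8 the only hydrogen. Ring B is a 1,2,3,4-tetrasubstituted benzene: C1' is bonded to C3, C2' bears a methoxy group that must stay distinct from three free phenols, C3' a prenyl group between two oxygens, and C4' a hydroxyl group. The fragile groups are the two trisubstituted alkenes, each ortho to a phenol (acid closes them to chromans, electrophilic halogen and oxidants attack them), and the C2=C3 vinylogous ester of ring C, which hard nucleophiles open. The real difficulty is regiochemical: the prenyl group must sit at C6 and not at C8, two positions that are both flanked by oxygen in any phloroglucinol precursor and that interchange when a 2-prenylphloroglucinol ketone closes through one or the other ortho hydroxyl. The feature exploited is that the two bonds joining ring A to ring C, C8a–O1 and C4a–C4, start from adjacent ring carbons, and that C4a is flanked by the C5 oxygen whereas C8a is flanked by C8–H. Without these two bonds ring A is a C2-symmetric 2-prenylresorcinol diether in which C6 is the unique carbon between the two oxygens, so an aryne C4a≡C8a can take up O1 and C4 in one operation, oriented by the C5 oxygen, with the C6/C8 question already settled by symmetry.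

## Logic of the disconnections

**27 to 26.** The three O–CH2 acetal bonds at O5, O7 and O4' are cut last. One acid-labile group type masks all three phenols, leaves the 2'-methyl ether distinct, and is the directing group for every metalation of the route. There is no skeletal gain. The forward step must remove three acetals with brief acid without closing either prenyl group onto its neighbouring phenol.

**26 to 14 and 23 (through 24 and 25).** Three bonds of ring C are cut: O1–C2 (back to 25), then C8a–O1 and C4a–C4 together (back to 24 and 23). The cut is made here because these two bonds leave ring A from adjacent carbons, which is the signature of an aryne, and because the acid 23 already holds C2, C3, C4, O1 and ring B. The gain is large: 26 falls into two fragments of similar size, ring A needs no oxygen at C8a and no differentiation of its two oxygens, and the C6 versus C8 placement of the prenyl group is no longer a question. The forward step demands that the carboxylate oxygen adds to C8a and not to C4a, that the aryl anion acylates itself faster than it is protonated, and that the prenyl alkenes stay spectators towards 24.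

**23 to 22, and 22 to 18 and 19.** The ester O–CH3 bond and then the C3–C1' bond are cut. The three-carbon β-methoxyacrylate unit is available as the alkenyl iodide 19, so ring B only has to be an aryl nucleophile. The gain is that 18 is a plain bromoarene with ring B fully substituted. The forward coupling must tolerate one ortho substituent on the arylzinc, and the hydrolysis must spare the enol ether.

**18 to 16, and 16 to 15.** The C3'–CH2 bond of the prenyl group and the O4'–CH2 acetal bond are cut. C3' is the only ring carbon between two oxygens, so a deprotonation finds it, and the bromine of 15 already marks C1' (para to O4', ortho to the methoxy group). The forward step needs a base that removes this proton without exchanging or eliminating the bromine.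

**14 to 12, 12 to 8, and 8 to 7.** The O–S bond of the triflate, the C–Si bond and the carbamate C–O bond are cut. The ortho-silyl triflate pattern is written onto the ring by a carbamate-directed metalation and then unmasked. The demand is metalation at the carbon ortho to the carbamate rather than at the one ortho to the remaining acetal, and carbamate removal under conditions that leave acetals and alkene alone.

**7 to 4, 4 to 2, and 2 to 1.** The aryl C–O bond (an oxygen that is not in the target and leaves as triflate), the C–CH2 bond of the prenyl group and the two acetal bonds are cut. In 2 the carbon between the acetals is unique, and in 4 the two remaining ortho positions are equivalent, so neither metalation has a regiochemical choice. The demand is ring metalation next to an acetal oxygen in preference to deprotonation of the benzylic and allylic CH2 of 4.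

## Other disconnections considered

**Alternative 1:** The first plan that comes to mind cuts O1–C2 and C2–C3. Deoxybenzoin A1 would be closed to ring C with a one-carbon electrophile such as N,N-dimethylformamide dimethyl acetal. A1 needs three differently treated oxygens on ring A (free at C8a, protected at C5 and C7), because closure through the other ortho oxygen would give the C8-prenyl isomer. Its aryl ketone bond has to be made by C-acylation of a phloroglucinol nucleus, classically under acid that neither prenyl groups nor acetals tolerate. The chosen plan needs only two identical oxygens on ring A, forms the aryl ketone bond under fluoride, and makes ring C in the same operation.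

**Alternative 2:** Cut C3–C1'. Suzuki–Miyaura coupling of 3-iodochromone A2 with boronate A3 would join the rings. The coupling itself is sound, but A2 rests on the same differentiated phloroglucinol ketone as A1, so the C6/C8 problem is only moved back. The usual iodine-mediated closure to A2 also exposes the prenyl alkene to an iodonium source, and A3 is an electron-rich ortho-alkoxy boronate of the kind prone to protodeboronation. The chosen plan makes the C3–C1' bond early on a simple acrylate and spends the convergent step on ring C.

**Alternative 3:** Cut C3–C1' in the biosynthetic sense. Chalcone A4 would undergo oxidative 1,2-shift of ring B from C2 to C3 with Tl(NO3)3 (trivalent thallium) or a hypervalent iodine reagent, followed by ring closure. The oxidant is an electrophile for alkenes, and the two trisubstituted prenyl alkenes of A4 are more electron-rich than its enone. The prenyl groups would therefore have to be introduced after the rearrangement, which brings back the regiochemical problem that the chosen plan removes by symmetry.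

Key step: step 11

Assumption: methyl (Z)-2-iodo-3-methoxyprop-2-enoate (19) is taken as a purchased building block. The target has no stereocentre, and the alkene geometry of 19, 22, 23 and 25 is not carried into it.

## Route

Step 1
Reactants: 1 resorcinol (benzene-1,3-diol)
Product: 2 1,3-bis(methoxymethoxy)benzene
Conditions: MOMCl (2.5 equiv), i-Pr2NEt, CH2Cl2, 0 °C → rt
Reagents that add atoms: chloromethyl methyl ether, COCCl
Why: Double O-alkylation of the phenol with an α-chloro ether (Williamson-type acetal formation); the acetal oxygens later direct both metalations of ring A.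

Step 2
Reactants: 2 1,3-bis(methoxymethoxy)benzene
Product: 4 1,3-bis(methoxymethoxy)-2-(3-methylbut-2-en-1-yl)benzene, via aryllithium 3 (not isolated)
Conditions: n-BuLi, TMEDA, THF, 0 °C; then CuI (10 mol %), 1-bromo-3-methylbut-2-ene, −78 °C → rt
Reagents that add atoms: 1-bromo-3-methylbut-2-ene, CC(C)=CCBr; n-butyllithium, [Li]CCCC (lithium of 3 only)
Why: Directed ortho metalation takes place at the one carbon activated by both acetal oxygens, and copper-catalysed allylation of the aryllithium should give the linear prenyl product; the C2-symmetry of 2 leaves no regiochemical choice.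

Step 3
Reactants: 4 1,3-bis(methoxymethoxy)-2-(3-methylbut-2-en-1-yl)benzene
Product: 7 2,4-bis(methoxymethoxy)-3-(3-methylbut-2-en-1-yl)phenol, via aryllithium 5 (not isolated), via dimethyl arylboronate 6 (not isolated)
Conditions: s-BuLi, TMEDA, THF, −78 °C; B(OMe)3, −78 °C → rt; then 30% aq. H2O2, aq. NaOH, 0 °C
Reagents that add atoms: hydrogen peroxide, OO (the phenol oxygen); trimethyl borate, COB(OC)OC (boron and methoxy groups of 6 only); sec-butyllithium, [Li]C(C)CC (lithium of 5 only)
Why: Directed ortho metalation next to an acetal oxygen (both such positions of 4 are equivalent), borylation, and oxidative 1,2-shift of the aryl group from boron to oxygen should give the phenol; coordination of the base to the acetal is expected to favour ring metalation over deprotonation of the prenyl CH2, and alkaline peroxide does not epoxidise an isolated alkene.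

Step 4
Reactants: 7 2,4-bis(methoxymethoxy)-3-(3-methylbut-2-en-1-yl)phenol
Product: 8 2,4-bis(methoxymethoxy)-3-(3-methylbut-2-en-1-yl)phenyl propan-2-ylcarbamate
Conditions: i-PrNCO, Et3N (10 mol %), CH2Cl2, rt
Reagents that add atoms: isopropyl isocyanate, CC(C)N=C=O
Why: Base-catalysed addition of the phenol to the isocyanate gives the secondary carbamate, which is both the directing group for step 5 and a group that leaves under mild base in step 6.

Step 5
Reactants: 8 2,4-bis(methoxymethoxy)-3-(3-methylbut-2-en-1-yl)phenyl propan-2-ylcarbamate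
Product: 12 2,4-bis(methoxymethoxy)-3-(3-methylbut-2-en-1-yl)-6-(trimethylsilyl)phenyl propan-2-ylcarbamate, via N-silyl carbamate 9 (not isolated), via lithiated N-silyl carbamate 10 (not isolated), via N-silyl C-silyl carbamate 11 (not isolated)
Conditions: TBSOTf, TMEDA, Et2O, 0 °C → rt; n-BuLi, TMEDA, −78 °C; TMSCl, −78 °C → rt; sat. aq. NaHSO4
Reagents that add atoms: chlorotrimethylsilane, C[Si](C)(C)Cl; tert-butyldimethylsilyl trifluoromethanesulfonate, CC(C)(C)[Si](C)(C)OS(=O)(=O)C(F)(F)F (silyl group of 9 to 11 only); n-butyllithium, [Li]CCCC (lithium of 10 only)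
Why: N-silylation in the flask turns the secondary carbamate into a tertiary one, the strongest oxygen-based directing group present, so directed ortho metalation should occur at C6 (ortho to the carbamate) and not at C5 (ortho to one acetal only); C-silylation and acidic work-up, which removes the N-silyl group, give 12.

Step 6
Reactants: 12 2,4-bis(methoxymethoxy)-3-(3-methylbut-2-en-1-yl)-6-(trimethylsilyl)phenyl propan-2-ylcarbamate
Product: 14 2,4-bis(methoxymethoxy)-3-(3-methylbut-2-en-1-yl)-6-(trimethylsilyl)phenyl trifluoromethanesulfonate, via silyl phenol 13 (not isolated)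
Conditions: DBU, Et2NH, MeCN, 40 °C; then PhNTf2, rt
Reagents that add atoms: N-phenylbis(trifluoromethanesulfonimide), O=S(=O)(N(c1ccccc1)S(=O)(=O)C(F)(F)F)C(F)(F)F
Why: Deprotonation at nitrogen and E1cB loss of isopropyl isocyanate (trapped by diethylamine as a urea) frees the phenoxide, which is triflated in the same flask; base-only conditions leave acetals, alkene and the C–Si bond untouched.

Step 7
Reactants: 15 4-bromo-3-methoxyphenol
Product: 16 1-bromo-2-methoxy-4-(methoxymethoxy)benzene
Conditions: MOMCl, i-Pr2NEt, CH2Cl2, 0 °C → rt
Reagents that add atoms: chloromethyl methyl ether, COCCl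
Why: O-alkylation of the phenol with an α-chloro ether; the bromine of 15 already fixes C1' para to O4' and ortho to the methoxy group.

Step 8
Reactants: 16 1-bromo-2-methoxy-4-(methoxymethoxy)benzene
Product: 18 1-bromo-2-methoxy-4-(methoxymethoxy)-3-(3-methylbut-2-en-1-yl)benzene, via aryllithium 17 (not isolated)
Conditions: LiN(i-Pr)2 (LDA), THF, −78 °C; then CuI (10 mol %), 1-bromo-3-methylbut-2-ene, −78 → 0 °C
Reagents that add atoms: 1-bromo-3-methylbut-2-ene, CC(C)=CCBr; lithium diisopropylamide, CC(C)[N-]C(C)C.[Li+] (lithium of 17 only)
Why: An amide base deprotonates without bromine–lithium exchange, and the C–H between the methoxy and acetal oxygens is the most acidic and the best coordinated (directed ortho metalation); the anion is meta to bromine and cannot eliminate LiBr, and copper-catalysed allylation should give the linear prenyl group.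

Step 9
Reactants: 18 1-bromo-2-methoxy-4-(methoxymethoxy)-3-(3-methylbut-2-en-1-yl)benzene; 19 methyl (Z)-2-iodo-3-methoxyprop-2-enoate
Product: 22 methyl (E)-3-methoxy-2-[2-methoxy-4-(methoxymethoxy)-3-(3-methylbut-2-en-1-yl)phenyl]prop-2-enoate, via aryllithium 20 (not isolated), via arylzinc chloride 21 (not isolated)
Conditions: n-BuLi, THF, −78 °C; ZnCl2, −78 °C → rt; then 19, Pd(PPh3)4 (5 mol %), THF, 50 °C
Reagents that add atoms: n-butyllithium, [Li]CCCC (lithium of 20 only); zinc chloride, Cl[Zn]Cl (zinc and chlorine of 21 only)
Why: Bromine–lithium exchange, transmetalation to zinc and Negishi coupling; zerovalent palladium inserts into the alkenyl C–I bond and the coupling proceeds with retention, so the aryl group takes the place of iodine (the descriptor changes from Z to E by priority only).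

Step 10
Reactants: 22 methyl (E)-3-methoxy-2-[2-methoxy-4-(methoxymethoxy)-3-(3-methylbut-2-en-1-yl)phenyl]prop-2-enoate
Product: 23 (E)-3-methoxy-2-[2-methoxy-4-(methoxymethoxy)-3-(3-methylbut-2-en-1-yl)phenyl]prop-2-enoic acid
Conditions: LiOH·H2O, THF/MeOH/H2O, rt; then 1 M HCl to pH 4, 0 °C
Reagents that add atoms: lithium hydroxide, [Li+].[OH-] (the hydroxyl oxygen of the acid)
Why: Saponification of the methyl ester; the β-methoxy group makes the β-carbon a poor acceptor, so attack at the ester carbonyl should dominate, and cold, brief acidification to pH 4 spares the acetal.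

Step 11
Reactants: 14 2,4-bis(methoxymethoxy)-3-(3-methylbut-2-en-1-yl)-6-(trimethylsilyl)phenyl trifluoromethanesulfonate; 23 (E)-3-methoxy-2-[2-methoxy-4-(methoxymethoxy)-3-(3-methylbut-2-en-1-yl)phenyl]prop-2-enoic acid
Product: 26 3-[2-methoxy-4-(methoxymethoxy)-3-(3-methylbut-2-en-1-yl)phenyl]-5,7-bis(methoxymethoxy)-6-(3-methylbut-2-en-1-yl)-4H-chromen-4-one, via aryne 24 (not isolated), via hydroxyaryl ketone 25 (not isolated)
Conditions: CsF (4 equiv), 23 (1.3 equiv), THF, 125 °C, sealed tube
Reagents that add atoms: none
Why: Fluoride attacks silicon of 14 and triflate leaves from the neighbouring carbon to give aryne 24. The cesium carboxylate of 23 should add through oxygen to the aryne carbon remote from the flanking acetal oxygen (the future C8a): this terminus is the more electrophilic and less hindered one (its neighbour is C8–H), and addition there places the aryl anion at C4a, next to the inductively withdrawing C5–O bond. The aryl anion lies in the ring plane beside the twisted aryl ester and attacks the ester carbonyl (4-exo-trig); the strained four-membered alkoxide opens by C–O cleavage to the ortho-acyl phenoxide of 25, a net insertion of the aryne into the C(acyl)–O bond. The phenoxide then closes ring C by 6-endo-trig conjugate addition to the β-methoxy enone and E1cB loss of methoxide, the same closure as in the classical enaminone route to isoflavones. The closest known reaction type is the fluoride-induced C–O addition of carboxylic acids to arynes, which gives ortho-hydroxyaryl ketones and, from unsaturated acids, chroman-4-ones and flavones. No stereocentre is formed and the alkene geometry of 23 is erased. The step needs three selectivities: the sense of addition, secured by the C5 acetal oxygen; carbonyl attack rather than attack at the β-carbon (which would lead to a 3-arylcoumarin), favoured by the in-plane anion and the donor methoxy group; and acyl transfer faster than protonation, favoured by the aprotic medium and high temperature. The prenyl alkenes should stay spectators because the anionic oxygen nucleophile, used in excess, is far more reactive towards 24 than an alkene in an ene reaction.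

Step 12
Reactants: 26 3-[2-methoxy-4-(methoxymethoxy)-3-(3-methylbut-2-en-1-yl)phenyl]-5,7-bis(methoxymethoxy)-6-(3-methylbut-2-en-1-yl)-4H-chromen-4-one
Product: 27 2'-methoxylupalbigenin, 5,7-dihydroxy-3-[4-hydroxy-2-methoxy-3-(3-methylbut-2-en-1-yl)phenyl]-6-(3-methylbut-2-en-1-yl)-4H-chromen-4-one
Conditions: 3 M aq. HCl, MeOH, 50 °C, short reaction time
Reagents that add atoms: none
Why: Acid-catalysed acetal exchange with methanol removes the three methoxymethyl groups (the C5 acetal, next to the carbonyl, first); the methyl ether is inert, and brief mild acid is the standard way to unmask prenylated flavonoid phenols without chroman formation.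

## Compound list

1 | resorcinol (benzene-1,3-diol) | Oc1cccc(O)c1 | starting material
2 | 1,3-bis(methoxymethoxy)benzene | COCOc1cccc(OCOC)c1 | intermediate
3 | [2,6-bis(methoxymethoxy)phenyl]lithium | [Li]c1c(OCOC)cccc1OCOC | intermediate
4 | 1,3-bis(methoxymethoxy)-2-(3-methylbut-2-en-1-yl)benzene | COCOc1cccc(OCOC)c1CC=C(C)C | intermediate
5 | [2,4-bis(methoxymethoxy)-3-(3-methylbut-2-en-1-yl)phenyl]lithium | [Li]c1ccc(OCOC)c(CC=C(C)C)c1OCOC | intermediate
6 | dimethyl [2,4-bis(methoxymethoxy)-3-(3-methylbut-2-en-1-yl)phenyl]boronate | COB(OC)c1ccc(OCOC)c(CC=C(C)C)c1OCOC | intermediate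
7 | 2,4-bis(methoxymethoxy)-3-(3-methylbut-2-en-1-yl)phenol | Oc1ccc(OCOC)c(CC=C(C)C)c1OCOC | intermediate
8 | 2,4-bis(methoxymethoxy)-3-(3-methylbut-2-en-1-yl)phenyl propan-2-ylcarbamate | CC(C)NC(=O)Oc1ccc(OCOC)c(CC=C(C)C)c1OCOC | intermediate
9 | 2,4-bis(methoxymethoxy)-3-(3-methylbut-2-en-1-yl)phenyl N-(tert-butyldimethylsilyl)-N-(propan-2-yl)carbamate | CC(C)N(C(=O)Oc1ccc(OCOC)c(CC=C(C)C)c1OCOC)[Si](C)(C)C(C)(C)C | intermediate
10 | 6-lithio derivative of 9, [2-{[(tert-butyldimethylsilyl)(propan-2-yl)carbamoyl]oxy}-3,5-bis(methoxymethoxy)-4-(3-methylbut-2-en-1-yl)phenyl]lithium | CC(C)N(C(=O)Oc1c([Li])cc(OCOC)c(CC=C(C)C)c1OCOC)[Si](C)(C)C(C)(C)C | intermediate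
11 | 2,4-bis(methoxymethoxy)-3-(3-methylbut-2-en-1-yl)-6-(trimethylsilyl)phenyl N-(tert-butyldimethylsilyl)-N-(propan-2-yl)carbamate | CC(C)N(C(=O)Oc1c([Si](C)(C)C)cc(OCOC)c(CC=C(C)C)c1OCOC)[Si](C)(C)C(C)(C)C | intermediate
12 | 2,4-bis(methoxymethoxy)-3-(3-methylbut-2-en-1-yl)-6-(trimethylsilyl)phenyl propan-2-ylcarbamate | CC(C)NC(=O)Oc1c([Si](C)(C)C)cc(OCOC)c(CC=C(C)C)c1OCOC | intermediate
13 | 2,4-bis(methoxymethoxy)-3-(3-methylbut-2-en-1-yl)-6-(trimethylsilyl)phenol | Oc1c([Si](C)(C)C)cc(OCOC)c(CC=C(C)C)c1OCOC | intermediate
14 | 2,4-bis(methoxymethoxy)-3-(3-methylbut-2-en-1-yl)-6-(trimethylsilyl)phenyl trifluoromethanesulfonate | O=S(=O)(Oc1c([Si](C)(C)C)cc(OCOC)c(CC=C(C)C)c1OCOC)C(F)(F)F | intermediate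
15 | 4-bromo-3-methoxyphenol | COc1cc(O)ccc1Br | starting material
16 | 1-bromo-2-methoxy-4-(methoxymethoxy)benzene | COCOc1ccc(Br)c(OC)c1 | intermediate
17 | [3-bromo-2-methoxy-6-(methoxymethoxy)phenyl]lithium | [Li]c1c(OCOC)ccc(Br)c1OC | intermediate
18 | 1-bromo-2-methoxy-4-(methoxymethoxy)-3-(3-methylbut-2-en-1-yl)benzene | COCOc1ccc(Br)c(OC)c1CC=C(C)C | intermediate
19 | methyl (Z)-2-iodo-3-methoxyprop-2-enoate | CO/C=C(\I)C(=O)OC | starting material
20 | [2-methoxy-4-(methoxymethoxy)-3-(3-methylbut-2-en-1-yl)phenyl]lithium | [Li]c1ccc(OCOC)c(CC=C(C)C)c1OC | intermediate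
21 | chloro[2-methoxy-4-(methoxymethoxy)-3-(3-methylbut-2-en-1-yl)phenyl]zinc | Cl[Zn]c1ccc(OCOC)c(CC=C(C)C)c1OC | intermediate
22 | methyl (E)-3-methoxy-2-[2-methoxy-4-(methoxymethoxy)-3-(3-methylbut-2-en-1-yl)phenyl]prop-2-enoate | CO/C=C(\c1ccc(OCOC)c(CC=C(C)C)c1OC)C(=O)OC | intermediate
23 | (E)-3-methoxy-2-[2-methoxy-4-(methoxymethoxy)-3-(3-methylbut-2-en-1-yl)phenyl]prop-2-enoic acid | CO/C=C(\c1ccc(OCOC)c(CC=C(C)C)c1OC)C(=O)O | intermediate
24 | 3,5-bis(methoxymethoxy)-4-(3-methylbut-2-en-1-yl)benzyne (1,2-didehydrobenzene) | C1#CC(OCOC)=C(CC=C(C)C)C(OCOC)=C1 | intermediate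
25 | (E)-1-[6-hydroxy-2,4-bis(methoxymethoxy)-3-(3-methylbut-2-en-1-yl)phenyl]-3-methoxy-2-[2-methoxy-4-(methoxymethoxy)-3-(3-methylbut-2-en-1-yl)phenyl]prop-2-en-1-one | CO/C=C(/C(=O)c1c(O)cc(OCOC)c(CC=C(C)C)c1OCOC)c1ccc(OCOC)c(CC=C(C)C)c1OC | intermediate
26 | 3-[2-methoxy-4-(methoxymethoxy)-3-(3-methylbut-2-en-1-yl)phenyl]-5,7-bis(methoxymethoxy)-6-(3-methylbut-2-en-1-yl)-4H-chromen-4-one | COc1c(-c2coc3cc(OCOC)c(CC=C(C)C)c(OCOC)c3c2=O)ccc(OCOC)c1CC=C(C)C | intermediate
27 | 2'-methoxylupalbigenin, 5,7-dihydroxy-3-[4-hydroxy-2-methoxy-3-(3-methylbut-2-en-1-yl)phenyl]-6-(3-methylbut-2-en-1-yl)-4H-chromen-4-one | COc1c(-c2coc3cc(O)c(CC=C(C)C)c(O)c3c2=O)ccc(O)c1CC=C(C)C | target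

## Step count and least certain steps

Total step count: 12. Longest linear sequence: 8 steps (steps 1 to 6, then 11 and 12, from 1). The ring B branch (steps 7 to 10) joins at step 11.

**Step 11 (key step).** The most likely failure is protonation of the aryl anion before the four-membered acyl transfer. The proton source is the hydrogen fluoride set free when the acid meets fluoride, and the result is plain O-arylation that cannot continue to ring C. A second risk is loss of 24 by ene reaction with a prenyl group or by self-condensation. The fallback builds the same ortho-acyl phenoxide stepwise by anionic acylation. It sets out from 23 and 4 and comes back at 26.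
- 23 is converted into (E)-N,3-dimethoxy-N-methyl-2-[2-methoxy-4-(methoxymethoxy)-3-(3-methylbut-2-en-1-yl)phenyl]prop-2-enamide F1 (carbodiimide coupling with N,O-dimethylhydroxylamine hydrochloride).
- 4 is borylated at its only unhindered position ([Ir(OMe)(cod)]2, 4,4'-di-tert-butyl-2,2'-bipyridine, bis(pinacolato)diboron) to 2-[3,5-bis(methoxymethoxy)-4-(3-methylbut-2-en-1-yl)phenyl]-4,4,5,5-tetramethyl-1,3,2-dioxaborolane F2.
- F2 is oxidised (H2O2, NaOH) to the C2-symmetric 3,5-bis(methoxymethoxy)-4-(3-methylbut-2-en-1-yl)phenol F3.
- F3 is protected as 1,3-bis(methoxymethoxy)-2-(3-methylbut-2-en-1-yl)-5-{[2-(trimethylsilyl)ethoxy]methoxy}benzene F4.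
- Ortho-lithiation of F4 (n-BuLi, TMEDA) between its two different acetal oxygens, a position that symmetry makes unique, and addition to F1 gives (E)-1-[2,4-bis(methoxymethoxy)-3-(3-methylbut-2-en-1-yl)-6-{[2-(trimethylsilyl)ethoxy]methoxy}phenyl]-3-methoxy-2-[2-methoxy-4-(methoxymethoxy)-3-(3-methylbut-2-en-1-yl)phenyl]prop-2-en-1-one F5.
- Tetrabutylammonium fluoride removes only the silylethoxymethyl group of F5, and the phenoxide so freed closes ring C by the addition–elimination of step 11 to give 26.

**Step 8.** The risks are deprotonation next to bromine followed by loss of LiBr, migration of bromine between aryllithium species, and allylic transposition during the alkylation. The fallback removes the bromine during the metalation. It sets out from 16 and comes back at 18. Bromine–lithium exchange (n-BuLi) and silylation give [2-methoxy-4-(methoxymethoxy)phenyl]trimethylsilane F8. Lithiation of F8 between the two oxygens (n-BuLi, TMEDA) and copper-catalysed prenylation give [2-methoxy-4-(methoxymethoxy)-3-(3-methylbut-2-en-1-yl)phenyl]trimethylsilane F9. Ipso-bromodesilylation of F9 (N-bromosuccinimide, MeCN, 0 °C), at the carbon para to the acetal oxygen, returns 18.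

**Step 5.** The risks are transfer of the silyl triflate to an acetal oxygen (acetal cleavage) before N-silylation is complete, and metalation at C5 next to the remaining acetal. The fallback uses a tertiary carbamate that needs no silyl triflate. It sets out from 7 and comes back at 13. Carbamoylation of 7 (diethylcarbamoyl chloride, K2CO3) gives 2,4-bis(methoxymethoxy)-3-(3-methylbut-2-en-1-yl)phenyl diethylcarbamate F6. Metalation of F6 (s-BuLi, TMEDA, −78 °C) and trapping with TMSCl give 2,4-bis(methoxymethoxy)-3-(3-methylbut-2-en-1-yl)-6-(trimethylsilyl)phenyl diethylcarbamate F7. Reductive cleavage of F7 with LiAlH4 gives 13, which is triflated with PhNTf2 as in the second half of step 6.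

**Step 10.** The risks are hydroxide attack at the β-carbon of the enol ether (addition–elimination, then loss of the formyl carbon) in competition with slow hydrolysis of the hindered ester, and loss of the acetal during acidification. The fallback frees the acid without hydroxide or acid. It sets out from 19 and 21 and comes back at 23. Transesterification of 19 (allyl alcohol, Ti(Oi-Pr)4) gives prop-2-en-1-yl (Z)-2-iodo-3-methoxyprop-2-enoate F10. Negishi coupling of 21 with F10 under the conditions of step 9 gives prop-2-en-1-yl (E)-3-methoxy-2-[2-methoxy-4-(methoxymethoxy)-3-(3-methylbut-2-en-1-yl)phenyl]prop-2-enoate F11. Allyl transfer from F11 to morpholine with Pd(PPh3)4 gives 23 under neutral conditions.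

## Further compounds

F1 | step 11 | (E)-N,3-dimethoxy-N-methyl-2-[2-methoxy-4-(methoxymethoxy)-3-(3-methylbut-2-en-1-yl)phenyl]prop-2-enamide | CO/C=C(\c1ccc(OCOC)c(CC=C(C)C)c1OC)C(=O)N(C)OC
F2 | step 11 | 2-[3,5-bis(methoxymethoxy)-4-(3-methylbut-2-en-1-yl)phenyl]-4,4,5,5-tetramethyl-1,3,2-dioxaborolane | COCOc1cc(B2OC(C)(C)C(C)(C)O2)cc(OCOC)c1CC=C(C)C
F3 | step 11 | 3,5-bis(methoxymethoxy)-4-(3-methylbut-2-en-1-yl)phenol | Oc1cc(OCOC)c(CC=C(C)C)c(OCOC)c1
F4 | step 11 | 1,3-bis(methoxymethoxy)-2-(3-methylbut-2-en-1-yl)-5-{[2-(trimethylsilyl)ethoxy]methoxy}benzene | C[Si](C)(C)CCOCOc1cc(OCOC)c(CC=C(C)C)c(OCOC)c1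
F5 | step 11 | (E)-1-[2,4-bis(methoxymethoxy)-3-(3-methylbut-2-en-1-yl)-6-{[2-(trimethylsilyl)ethoxy]methoxy}phenyl]-3-methoxy-2-[2-methoxy-4-(methoxymethoxy)-3-(3-methylbut-2-en-1-yl)phenyl]prop-2-en-1-one | CO/C=C(/C(=O)c1c(OCOCC[Si](C)(C)C)cc(OCOC)c(CC=C(C)C)c1OCOC)c1ccc(OCOC)c(CC=C(C)C)c1OC
F6 | step 5 | 2,4-bis(methoxymethoxy)-3-(3-methylbut-2-en-1-yl)phenyl diethylcarbamate | CCN(CC)C(=O)Oc1ccc(OCOC)c(CC=C(C)C)c1OCOC
F7 | step 5 | 2,4-bis(methoxymethoxy)-3-(3-methylbut-2-en-1-yl)-6-(trimethylsilyl)phenyl diethylcarbamate | CCN(CC)C(=O)Oc1c([Si](C)(C)C)cc(OCOC)c(CC=C(C)C)c1OCOC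
F8 | step 8 | [2-methoxy-4-(methoxymethoxy)phenyl]trimethylsilane | COCOc1ccc([Si](C)(C)C)c(OC)c1
F9 | step 8 | [2-methoxy-4-(methoxymethoxy)-3-(3-methylbut-2-en-1-yl)phenyl]trimethylsilane | COCOc1ccc([Si](C)(C)C)c(OC)c1CC=C(C)C
F10 | step 10 | prop-2-en-1-yl (Z)-2-iodo-3-methoxyprop-2-enoate | CO/C=C(\I)C(=O)OCC=C
F11 | step 10 | prop-2-en-1-yl (E)-3-methoxy-2-[2-methoxy-4-(methoxymethoxy)-3-(3-methylbut-2-en-1-yl)phenyl]prop-2-enoate | CO/C=C(\c1ccc(OCOC)c(CC=C(C)C)c1OC)C(=O)OCC=C
A1 | alternative 1 | 1-[6-hydroxy-2,4-bis(methoxymethoxy)-3-(3-methylbut-2-en-1-yl)phenyl]-2-[2-methoxy-4-(methoxymethoxy)-3-(3-methylbut-2-en-1-yl)phenyl]ethan-1-one | O=C(Cc1ccc(OCOC)c(CC=C(C)C)c1OC)c1c(O)cc(OCOC)c(CC=C(C)C)c1OCOC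
A2 | alternative 2 | 3-iodo-5,7-bis(methoxymethoxy)-6-(3-methylbut-2-en-1-yl)-4H-chromen-4-one | O=c1c(I)coc2cc(OCOC)c(CC=C(C)C)c(OCOC)c12
A3 | alternative 2 | 2-[2-methoxy-4-(methoxymethoxy)-3-(3-methylbut-2-en-1-yl)phenyl]-4,4,5,5-tetramethyl-1,3,2-dioxaborolane | COCOc1ccc(B2OC(C)(C)C(C)(C)O2)c(OC)c1CC=C(C)C
A4 | alternative 3 | (E)-1-[6-hydroxy-2,4-bis(methoxymethoxy)-3-(3-methylbut-2-en-1-yl)phenyl]-3-[2-methoxy-4-(methoxymethoxy)-3-(3-methylbut-2-en-1-yl)phenyl]prop-2-en-1-one | O=C(/C=C/c1ccc(OCOC)c(CC=C(C)C)c1OC)c1c(O)cc(OCOC)c(CC=C(C)C)c1OCOC
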